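**Retrosynthetic overview**
- The target comes from its bis(triisopropylsilyl) ether by Si–O cleavage (last step).
- C4–C6' (the only bond between the halves and the only stereocentre) comes from an enantioselective hydroarylative homodimerisation of one 8-prenyl-2H-chromen-5-ol. One molecule reacts as an ortho-quinone methide and its pyran ring becomes the chromane (ring B); the other reacts as a phenol at C6 and its pyran ring stays the chromene (ring A).
- The C8 prenyl group comes from an aryl prenyl ether (C–O bond at the 5-oxygen), moved to the para carbon by a Claisen–Cope sequence.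
- The pyran O1–C2 bond comes from oxa-6π ring closure of the vinyl ortho-quinone methide made from dihydroresveratrol and 3-methylbut-2-enal. This C–O closure turns one of the two equivalent resorcinol oxygens into the ring oxygen and leaves the other as the handle that fixes all later regiochemistry.
- Ring order: the pyran ring is closed first, on the monomer. Both pyran rings of the target come from it, so no ring is formed after step 1.

Assumptions: the stereocentre of the given SMILES is read as (4R); the phosphoric acid enantiomer that gives it is meant; dihydroresveratrol is taken as commercial.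

Step 1
Reactants: 1 5-[2-(4-hydroxyphenyl)ethyl]benzene-1,3-diol (dihydroresveratrol); 2 3-methylbut-2-enal
Product: 4 7-[2-(4-hydroxyphenyl)ethyl]-2,2-dimethyl-2H-chromen-5-ol, via vinyl ortho-quinone methide 3 (not isolated)
Conditions: 2 (1.1 equiv), ethylenediammonium diacetate (10 mol%), toluene/DMF 9:1, 110 °C, 8 h
Reagents that add atoms: none
Why: Amine-catalysed Knoevenagel-type condensation at the carbon between the two hydroxyls gives 3, whose oxa-6π electrocyclisation forms the O1–C2 bond (formal [3+3] chromene annulation, as used for cannabichromene); the resorcinol is symmetric, so either oxygen gives the same chromene, and no stereocentre is formed.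

Step 2
Reactants: 4 7-[2-(4-hydroxyphenyl)ethyl]-2,2-dimethyl-2H-chromen-5-ol
Product: 5 2,2-dimethyl-7-{2-[4-(triisopropylsilyloxy)phenyl]ethyl}-2H-chromen-5-ol
Conditions: iPr3SiCl (1.05 equiv), imidazole (2.5 equiv), DMF, −20 to 0 °C
Reagents that add atoms: chlorotriisopropylsilane (iPr3SiCl), CC(C)[Si](Cl)(C(C)C)C(C)C
Why: Silyl ether formation under steric control: the bulky silyl chloride takes the unhindered 4'-phenol and leaves the 5-OH, which is ortho-substituted and peri to C4–H; no stereocentre.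

Step 3
Reactants: 5 2,2-dimethyl-7-{2-[4-(triisopropylsilyloxy)phenyl]ethyl}-2H-chromen-5-ol; 6 1-bromo-3-methylbut-2-ene (prenyl bromide)
Product: 7 2,2-dimethyl-5-(3-methylbut-2-enyloxy)-7-{2-[4-(triisopropylsilyloxy)phenyl]ethyl}-2H-chromene
Conditions: 6 (1.3 equiv), K2CO3 (2 equiv), acetone, 50 °C
Reagents that add atoms: none
Why: Williamson ether synthesis on the only free phenol puts the prenyl group on the oxygen that lies para to C8; no stereocentre.

Step 4
Reactants: 7 2,2-dimethyl-5-(3-methylbut-2-enyloxy)-7-{2-[4-(triisopropylsilyloxy)phenyl]ethyl}-2H-chromene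
Product: 10 2,2-dimethyl-8-(3-methylbut-2-enyl)-7-{2-[4-(triisopropylsilyloxy)phenyl]ethyl}-2H-chromen-5-ol, via ortho-dienone 8 (not isolated), via para-dienone 9 (not isolated)
Conditions: decalin (0.05 M), 190 °C, sealed tube, Ar
Reagents that add atoms: none
Why: Aromatic Claisen rearrangement to C6 gives 8, whose tert-alkyl group is squeezed between C5=O and the C7 side chain, so Cope rearrangement to C8 (para-Claisen, Claisen–Cope sequence) should outrun enolisation, and tautomerisation of 9 gives the linear prenyl group at C8; no stereocentre.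

Step 5
Reactants: 10 2,2-dimethyl-8-(3-methylbut-2-enyl)-7-{2-[4-(triisopropylsilyloxy)phenyl]ethyl}-2H-chromen-5-ol (two molecules)
Product: 12 (4R)-4-[5-hydroxy-2,2-dimethyl-8-(3-methylbut-2-enyl)-7-{2-[4-(triisopropylsilyloxy)phenyl]ethyl}-2H-chromen-6-yl]-2,2-dimethyl-8-(3-methylbut-2-enyl)-7-{2-[4-(triisopropylsilyloxy)phenyl]ethyl}chroman-5-ol, via ortho-quinone methide 11 (not isolated)
Conditions: 3,3'-bis(2,4,6-triisopropylphenyl)-1,1'-binaphthyl-2,2'-diyl hydrogen phosphate (10 mol%, the antipode that gives the (4R)-dimer), toluene (0.5 M), 5 Å molecular sieves, 30 °C, to about 70% conversion, unreacted 10 recovered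
Reagents that add atoms: none
Why: Proposed new method: 10 is an ortho-hydroxystyrene, so the chiral phosphoric acid can shuttle the phenol proton to C3 and form the cyclic ortho-quinone methide 11 (a vinylogous ester of one fixed geometry) held by P–OH···O=C5, while the P=O oxygen binds the 5-OH of a second molecule of 10 and delivers its only free ring carbon C6 to one face of C4, which sets (4R); the closest known reaction type is the phosphoric-acid-catalysed enantioselective conjugate addition of indoles, naphthols or phenols to ortho-quinone methides made in situ from ortho-hydroxystyrenes or ortho-hydroxybenzyl alcohols (asymmetric Friedel–Crafts hydroarylation), not yet shown on a 2H-chromene or as a homodimerisation.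

Step 6
Reactants: 12 (4R)-bis(triisopropylsilyl) ether dimer
Product: 13 (4R)-4-[5-hydroxy-7-[2-(4-hydroxyphenyl)ethyl]-2,2-dimethyl-8-(3-methylbut-2-enyl)-2H-chromen-6-yl]-7-[2-(4-hydroxyphenyl)ethyl]-2,2-dimethyl-8-(3-methylbut-2-enyl)chroman-5-ol (CNP0103951.1)
Conditions: Bu4NF (2.4 equiv), AcOH (2.4 equiv), THF, 0 °C
Reagents that add atoms: none
Why: Fluoride-mediated cleavage of both aryl silyl ethers (driven by Si–F bond formation), buffered by AcOH so that the chromene, the prenyl groups and the C4 stereocentre are untouched.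

**Compound list**
1 | 5-[2-(4-hydroxyphenyl)ethyl]benzene-1,3-diol (dihydroresveratrol) | Oc1ccc(CCc2cc(O)cc(O)c2)cc1 | starting material
2 | 3-methylbut-2-enal | CC(C)=CC=O | starting material
3 | 3-hydroxy-5-[2-(4-hydroxyphenyl)ethyl]-2-(3-methylbut-2-enylidene)cyclohexa-3,5-dien-1-one (vinyl ortho-quinone methide) | CC(C)=CC=C1C(=O)C=C(CCc2ccc(O)cc2)C=C1O | intermediate
4 | 7-[2-(4-hydroxyphenyl)ethyl]-2,2-dimethyl-2H-chromen-5-ol | CC1(C)C=Cc2c(O)cc(CCc3ccc(O)cc3)cc2O1 | intermediate
5 | 2,2-dimethyl-7-{2-[4-(triisopropylsilyloxy)phenyl]ethyl}-2H-chromen-5-ol | CC1(C)C=Cc2c(O)cc(CCc3ccc(O[Si](C(C)C)(C(C)C)C(C)C)cc3)cc2O1 | intermediate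
6 | 1-bromo-3-methylbut-2-ene (prenyl bromide) | CC(C)=CCBr | starting material
7 | 2,2-dimethyl-5-(3-methylbut-2-enyloxy)-7-{2-[4-(triisopropylsilyloxy)phenyl]ethyl}-2H-chromene | CC1(C)C=Cc2c(OCC=C(C)C)cc(CCc3ccc(O[Si](C(C)C)(C(C)C)C(C)C)cc3)cc2O1 | intermediate
8 | 2,2-dimethyl-6-(2-methylbut-3-en-2-yl)-7-{2-[4-(triisopropylsilyloxy)phenyl]ethyl}-2H-chromen-5(6H)-one (ortho-dienone, racemic) | C=CC(C)(C)C1C(=O)C2=C(OC(C)(C)C=C2)C=C1CCc1ccc(O[Si](C(C)C)(C(C)C)C(C)C)cc1 | intermediate
9 | 2,2-dimethyl-8-(3-methylbut-2-enyl)-7-{2-[4-(triisopropylsilyloxy)phenyl]ethyl}-2H-chromen-5(8H)-one (para-dienone, racemic) | CC(C)=CCC1C(CCc2ccc(O[Si](C(C)C)(C(C)C)C(C)C)cc2)=CC(=O)C2=C1OC(C)(C)C=C2 | intermediate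
10 | 2,2-dimethyl-8-(3-methylbut-2-enyl)-7-{2-[4-(triisopropylsilyloxy)phenyl]ethyl}-2H-chromen-5-ol | CC(C)=CCc1c(CCc2ccc(O[Si](C(C)C)(C(C)C)C(C)C)cc2)cc(O)c2c1OC(C)(C)C=C2 | intermediate
11 | 2,2-dimethyl-8-(3-methylbut-2-enyl)-7-{2-[4-(triisopropylsilyloxy)phenyl]ethyl}-2,3-dihydro-5H-chromen-5-one (ortho-quinone methide tautomer of 10) | CC(C)=CCC1=C2OC(C)(C)CC=C2C(=O)C=C1CCc1ccc(O[Si](C(C)C)(C(C)C)C(C)C)cc1 | intermediate
12 | (4R)-4-[5-hydroxy-2,2-dimethyl-8-(3-methylbut-2-enyl)-7-{2-[4-(triisopropylsilyloxy)phenyl]ethyl}-2H-chromen-6-yl]-2,2-dimethyl-8-(3-methylbut-2-enyl)-7-{2-[4-(triisopropylsilyloxy)phenyl]ethyl}chroman-5-ol | CC(C)=CCc1c(CCc2ccc(O[Si](C(C)C)(C(C)C)C(C)C)cc2)c([C@H]2CC(C)(C)Oc3c(CC=C(C)C)c(CCc4ccc(O[Si](C(C)C)(C(C)C)C(C)C)cc4)cc(O)c32)c(O)c2c1OC(C)(C)C=C2 | intermediate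
13 | (4R)-4-[5-hydroxy-7-[2-(4-hydroxyphenyl)ethyl]-2,2-dimethyl-8-(3-methylbut-2-enyl)-2H-chromen-6-yl]-7-[2-(4-hydroxyphenyl)ethyl]-2,2-dimethyl-8-(3-methylbut-2-enyl)chroman-5-ol | CC(C)=CCc1c(CCc2ccc(O)cc2)c([C@H]2CC(C)(C)Oc3c(CC=C(C)C)c(CCc4ccc(O)cc4)cc(O)c32)c(O)c2c1OC(C)(C)C=C2 | target

**Step count and risks**
Total step count: 6. Longest linear sequence: 6 steps (1 → 4 → 5 → 7 → 10 → 12 → 13; compound 10 enters step 5 twice).

Step 5 (the new dimerisation) is the most likely to fail. The acid may be too weak to form 11 at a useful rate. The second molecule may attack through its alkene carbon C3 instead of C6. Product 12 still holds an ortho-hydroxystyrene and can go on to trimers. The enantioselectivity is untested. The fallback uses known chemistry, sets out from 10 and comes back at 12. Compound 10 is dimerised by an achiral Brønsted acid (p-toluenesulfonic acid 5 mol%, CH2Cl2, 0 °C; the known Friedel–Crafts alkylation of phenols by chroman-4-yl cations formed from 2,2-dimethyl-2H-chromenes) to give the racemic bis(triisopropylsilyl) ether dimer F4. Preparative chromatography on a chiral stationary phase (amylose tris(3,5-dimethylphenylcarbamate), supercritical CO2/iPrOH) then separates 12 from the (4S)-bis(triisopropylsilyl) ether dimer F5, at the cost of half the material.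

Step 4 (Claisen–Cope) is the second risk. Ortho-dienone 8 may enolise to the 6-(2-methylbut-3-en-2-yl) phenol, or the ether may lose the prenyl group at 190 °C. The fallback sets out from 5 and comes back at 10, so that 7 is not needed, and it replaces the rearrangement by halogenation and cross-coupling. Bromination para to the phenol (N-bromosuccinimide, MeCN, −20 °C) gives 8-bromo-2,2-dimethyl-7-{2-[4-(triisopropylsilyloxy)phenyl]ethyl}-2H-chromen-5-ol F3. A linear-selective Negishi coupling with 3-methylbut-2-enylzinc bromide (Me2C=CHCH2ZnBr 2.5 equiv, Pd(OAc)2 2 mol%, 2-dicyclohexylphosphino-2',6'-bis(dimethylamino)biphenyl 4 mol%, THF, 25 °C) then gives 10.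

Step 1 (chromene annulation) is the third risk. On the unprotected triphenol the aldehyde may add at C4 of the resorcinol (giving the 7-hydroxy-5-substituted isomer) or twice. The fallback sets out from 1 and comes back at 4 and builds the pyran ring through a chromanone. Friedel–Crafts acylation and oxa-Michael closure of 1 with 3-methylbut-2-enoic acid in P2O5/MeSO3H (70 °C) gives 5-hydroxy-7-[2-(4-hydroxyphenyl)ethyl]-2,2-dimethylchroman-4-one F1, the hydrogen-bonded isomer, which is separated from the 7-hydroxy isomer. NaBH4 in MeOH (0 °C) reduces it to 7-[2-(4-hydroxyphenyl)ethyl]-2,2-dimethylchromane-4,5-diol F2. Acid-catalysed dehydration (p-toluenesulfonic acid 2 mol%, toluene, 80 °C, high dilution) gives 4.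

**Further compounds**
F1 | step 1 | 5-hydroxy-7-[2-(4-hydroxyphenyl)ethyl]-2,2-dimethylchroman-4-one | CC1(C)CC(=O)c2c(O)cc(CCc3ccc(O)cc3)cc2O1
F2 | step 1 | 7-[2-(4-hydroxyphenyl)ethyl]-2,2-dimethylchromane-4,5-diol (racemic) | CC1(C)CC(O)c2c(O)cc(CCc3ccc(O)cc3)cc2O1
F3 | step 4 | 8-bromo-2,2-dimethyl-7-{2-[4-(triisopropylsilyloxy)phenyl]ethyl}-2H-chromen-5-ol | CC1(C)C=Cc2c(O)cc(CCc3ccc(O[Si](C(C)C)(C(C)C)C(C)C)cc3)c(Br)c2O1
F4 | step 5 | racemic 4-[5-hydroxy-2,2-dimethyl-8-(3-methylbut-2-enyl)-7-{2-[4-(triisopropylsilyloxy)phenyl]ethyl}-2H-chromen-6-yl]-2,2-dimethyl-8-(3-methylbut-2-enyl)-7-{2-[4-(triisopropylsilyloxy)phenyl]ethyl}chroman-5-ol | CC(C)=CCc1c(CCc2ccc(O[Si](C(C)C)(C(C)C)C(C)C)cc2)c(C2CC(C)(C)Oc3c(CC=C(C)C)c(CCc4ccc(O[Si](C(C)C)(C(C)C)C(C)C)cc4)cc(O)c32)c(O)c2c1OC(C)(C)C=C2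
F5 | step 5 | (4S)-4-[5-hydroxy-2,2-dimethyl-8-(3-methylbut-2-enyl)-7-{2-[4-(triisopropylsilyloxy)phenyl]ethyl}-2H-chromen-6-yl]-2,2-dimethyl-8-(3-methylbut-2-enyl)-7-{2-[4-(triisopropylsilyloxy)phenyl]ethyl}chroman-5-ol | CC(C)=CCc1c(CCc2ccc(O[Si](C(C)C)(C(C)C)C(C)C)cc2)c([C@@H]2CC(C)(C)Oc3c(CC=C(C)C)c(CCc4ccc(O[Si](C(C)C)(C(C)C)C(C)C)cc4)cc(O)c32)c(O)c2c1OC(C)(C)C=C2
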